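**Plan**

- Retrosynthesis: the six O-benzyl groups and an ynone triple bond go last. Then the C3''–C(=O) and C(=O)–C≡C bonds of the dihydrochalcone chain are cut, then ring D at C4''–C5'' and C6''–C1'' (plus C3''–C4''), then the CH2–cyclobutenone bond back to 8-formylkaempferide and cyclobutane-1,3-dione.
- Enabling feature: ring D is hexasubstituted (C1'' CH2 bridge, C2'' OH, C3'' acyl, C4'' OH, C5'' CH3, C6'' OCH3), with its oxygens in a 1,3,5 relation. OH, CH3, OCH3 and the CH2 bridge sit on the four adjacent carbons C4''–C5''–C6''–C1'', which is the pattern a 2-alkyl-3-alkoxyvinylketene (C1''–C4'') and an ynol ether (C5'', C6'') deliver, with the three oxygens differentiated as OH, OCH3 and OBn.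
- Forward order: rings A, B and C come with kaempferide. C8 is formylated and the phenols benzylated, cyclobutane-1,3-dione is joined by reductive alkylation and O-benzylated, and benzannulation with 1-methoxypropyne closes ring D.
- The acyl chain is then attached at C3'' by iodination and carbonylative alkynylation, and one hydrogenation saturates the alkyne and removes all benzyl groups.
- Stereochemistry: the target has no stereocentre and no stereogenic double bond. The one quaternary centre of a transient racemic intermediate is destroyed in the step that forms it.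

Key step: step 7

Shorthand in names: Flv = 3,5,7-tris(benzyloxy)-2-(4-methoxyphenyl)-4-oxo-4H-chromen-8-yl (tri-O-benzylkaempferide attached through C8).

Assumption: the Duff reaction of kaempferide is taken to follow the C8 preference usual for 5,7-dihydroxyflavones.

Assumption: 1-benzyloxy-4-ethynylbenzene is taken as a catalogue compound, and cyclobutane-1,3-dione is used freshly made as its enol.

**Route**

Step 1
Reactants: 1 kaempferide
Product: 3 8-formylkaempferide, via aldimine 2 (not isolated)
Conditions: hexamethylenetetramine, AcOH, 100 °C; then aq. HCl, 70 °C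
Reagents that add atoms: hexamethylenetetramine, C1N2CN3CN1CN(C2)C3; water, O
Why: Duff formylation: the iminium ion from protonated hexamethylenetetramine substitutes the phloroglucinol-type ring A ortho to the 7-hydroxyl at C8, the site that Duff and Mannich reactions of 5,7-dihydroxyflavones generally prefer over C6, and an internal hydride shift followed by acid hydrolysis of aldimine 2 should release the aldehyde.

Step 2
Reactants: 3 8-formylkaempferide
Product: 4 3,5,7-tri-O-benzyl-8-formylkaempferide (Flv-CHO)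
Conditions: BnBr (4.5 equiv), K2CO3, DMF, 70 °C
Reagents that add atoms: benzyl bromide, BrCc1ccccc1
Why: Williamson etherification: excess benzyl bromide and carbonate in warm DMF should alkylate the 3- and 7-hydroxyls quickly and the chelated 5-hydroxyl more slowly, while the aldehyde, now without an ortho hydroxyl, stays inert.

Step 3
Reactants: 5 3-ethoxycyclobut-2-en-1-one
Product: 6 cyclobutane-1,3-dione (enol form 3-hydroxycyclobut-2-en-1-one)
Conditions: 1 M aq. HCl, 0 °C to rt; evaporation, used at once
Reagents that add atoms: water, O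
Why: Acid hydrolysis of a vinylogous ester: protonation at C2, addition of water at C3 and loss of ethanol should give the dione, which is kept cold and used directly because it is prone to self-condensation.

Step 4
Reactants: 4 3,5,7-tri-O-benzyl-8-formylkaempferide; 6 cyclobutane-1,3-dione
Product: 8 3-hydroxy-2-(Flv-methyl)cyclobut-2-en-1-one, via alkylidenedione 7 (not isolated)
Conditions: Hantzsch ester (diethyl 2,6-dimethyl-1,4-dihydropyridine-3,5-dicarboxylate, 1.1 equiv), L-proline (20 mol%), CH2Cl2, rt
Reagents that add atoms: none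
Why: Three-component reductive alkylation (Knoevenagel condensation, then Hantzsch ester transfer hydrogenation): the very acidic dione should condense with the proline-derived iminium ion of 4 to the doubly activated alkylidene dione 7, which takes up hydride from the dihydropyridine faster than a second dione, leaving the C-alkylated dione as its stable enol.

Step 5
Reactants: 8 3-hydroxy-2-(Flv-methyl)cyclobut-2-en-1-one
Product: 9 3-benzyloxy-2-(Flv-methyl)cyclobut-2-en-1-one
Conditions: BnOH, PPh3, DIAD, THF, 0 °C to rt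
Reagents that add atoms: benzyl alcohol, OCc1ccccc1
Why: Mitsunobu etherification: the enol of 8 (a vinylogous carboxylic acid) is acidic enough to protonate the betaine and is then alkylated on oxygen by the benzyloxyphosphonium ion, and because the two oxygens of the 2-substituted dione are equivalent only one enol ether can form.

Step 6
Reactants: 10 chloroacetaldehyde dimethyl acetal
Product: 12 1-methoxyprop-1-yne, via sodium methoxyacetylide 11 (not isolated)
Conditions: NaNH2 (3 equiv), liq. NH3, −33 °C; then MeI; H2O work-up, distillation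
Reagents that add atoms: iodomethane, CI
Why: Base-induced double elimination and acetylide alkylation: NaNH2 should remove methanol and then HCl from the chloroacetal and deprotonate the resulting methoxyacetylene to 11, which is C-methylated by iodomethane in liquid ammonia.

Step 7
Reactants: 9 3-benzyloxy-2-(Flv-methyl)cyclobut-2-en-1-one; 12 1-methoxyprop-1-yne
Product: 17 8-(6-benzyloxy-4-hydroxy-2-methoxy-3-methylbenzyl)-3,5,7-tri-O-benzylkaempferide, via vinylketene 13 (not isolated), via vinylcyclobutenone 14 (not isolated), via dienylketene 15 (not isolated), via cyclohexadienone 16 (not isolated)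
Conditions: 12 (3 equiv), toluene, sealed tube, 80 °C then 120 °C
Reagents that add atoms: none
Why: Danheiser benzannulation of a cyclobutenone with an ynol ether, the closest known class being 3-oxygenated 2-alkylcyclobutenones heated with alkoxy- or silyloxyalkynes. Thermal four-electron conrotatory opening of 9 (C1–C4 bond) should give vinylketene 13, whose ketene C=C takes up 12 in a [2+2] cycloaddition to 14, forming the C4''–C5'' and C6''–C1'' bonds. A second four-electron opening gives dienylketene 15, and ring D closes by thermal six-electron disrotatory electrocyclization (C3''–C4'') to cyclohexadienone 16, which enolizes to the phenol. The selectivity required is the orientation of the [2+2] step, and it is secured by the polarization of the ynol ether: its methyl-bearing carbon is the nucleophilic terminus and bonds to the electrophilic ketene carbonyl carbon, so OCH3 ends up between CH3 and the CH2 bridge. No stereocentre survives, because the quaternary carbon of racemic 14 becomes trigonal on ring opening, and the geometry of 15 needed for closure is reached through reversible opening of 14. Substrate 9 has no free OH or NH to trap the ketenes, and the excess of 12 keeps cycloaddition ahead of ketene dimerization or acylation of the product phenol.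

Step 8
Reactants: 17 8-(6-benzyloxy-4-hydroxy-2-methoxy-3-methylbenzyl)-3,5,7-tri-O-benzylkaempferide
Product: 18 8-(6-benzyloxy-4-hydroxy-5-iodo-2-methoxy-3-methylbenzyl)-3,5,7-tri-O-benzylkaempferide
Conditions: NIS (1.05 equiv), MeCN/CH2Cl2, 0 °C
Reagents that add atoms: N-iodosuccinimide, O=C1CCC(=O)N1I
Why: Electrophilic aromatic iodination: the single free carbon of ring D (C3'', ortho to the free hydroxyl and to OBn, para to OCH3) is far more nucleophilic than C6 of the carbonyl-deactivated flavone ring A or the anisyl ring B, so one equivalent of NIS should iodinate only there.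

Step 9
Reactants: 18 8-(6-benzyloxy-4-hydroxy-5-iodo-2-methoxy-3-methylbenzyl)-3,5,7-tri-O-benzylkaempferide
Product: 19 8-(4,6-dibenzyloxy-5-iodo-2-methoxy-3-methylbenzyl)-3,5,7-tri-O-benzylkaempferide
Conditions: BnBr, K2CO3, DMF, 40 °C
Reagents that add atoms: benzyl bromide, BrCc1ccccc1
Why: Williamson etherification: capping the C4'' hydroxyl keeps the later ynone from cyclizing onto a free ortho phenol and lets all oxygen protecting groups fall in one final operation.

Step 10
Reactants: 19 8-(4,6-dibenzyloxy-5-iodo-2-methoxy-3-methylbenzyl)-3,5,7-tri-O-benzylkaempferide; 20 1-benzyloxy-4-ethynylbenzene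
Product: 21 1-[2,6-dibenzyloxy-4-methoxy-5-methyl-3-(Flv-methyl)phenyl]-3-(4-benzyloxyphenyl)prop-2-yn-1-one
Conditions: CO (1 atm), PdCl2(PPh3)2 (5 mol%), Et3N, THF, 50 °C
Reagents that add atoms: carbon monoxide, [C-]#[O+]
Why: Copper-free carbonylative Sonogashira coupling: oxidative addition of zerovalent palladium into the C–I bond, CO insertion (favoured for an electron-rich, doubly ortho-substituted aryl group), amine-assisted alkynylation and reductive elimination should give the aryl ynone with the carbonyl on C3''.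

Step 11
Reactants: 21 1-[2,6-dibenzyloxy-4-methoxy-5-methyl-3-(Flv-methyl)phenyl]-3-(4-benzyloxyphenyl)prop-2-yn-1-one
Product: 23 4'''-hydroxytrianguletin, via hexabenzyl dihydrochalcone 22 (not isolated)
Conditions: H2 (1 atm), Pd/C, THF/MeOH, rt
Reagents that add atoms: none
Why: Heterogeneous catalytic hydrogenation and hydrogenolysis: the conjugated alkyne should be saturated first to 22, then the six O-benzyl groups are cleaved, while the two chelated aryl ketones, the tetrasubstituted flavonol double bond, the diarylmethane and both methyl ethers are expected to resist Pd/C at 1 atm.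

**Compound list**

1 | kaempferide (3,5,7-trihydroxy-4'-methoxyflavone) | COc1ccc(-c2oc3cc(O)cc(O)c3c(=O)c2O)cc1 | starting material
2 | 8-(iminomethyl)kaempferide, the aldimine stage of the Duff reaction drawn free of the hexamine residue (formed in the flask) | COc1ccc(-c2oc3c(C=N)c(O)cc(O)c3c(=O)c2O)cc1 | intermediate
3 | 8-formylkaempferide | COc1ccc(-c2oc3c(C=O)c(O)cc(O)c3c(=O)c2O)cc1 | intermediate
4 | 3,5,7-tri-O-benzyl-8-formylkaempferide (Flv-CHO) | O=Cc1c(OCc2ccccc2)cc(OCc2ccccc2)c2c(=O)c(OCc3ccccc3)c(-c3ccc(OC)cc3)oc12 | intermediate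
5 | 3-ethoxycyclobut-2-en-1-one | CCOC1=CC(=O)C1 | starting material
6 | cyclobutane-1,3-dione | O=C1CC(=O)C1 | intermediate
7 | 2-(Flv-methylidene)cyclobutane-1,3-dione (formed in the flask) | O=C1CC(=O)C1=Cc1c(OCc2ccccc2)cc(OCc2ccccc2)c2c(=O)c(OCc3ccccc3)c(-c3ccc(OC)cc3)oc12 | intermediate
8 | 3-hydroxy-2-(Flv-methyl)cyclobut-2-en-1-one (enol of the 2-substituted cyclobutane-1,3-dione) | O=C1CC(O)=C1Cc1c(OCc2ccccc2)cc(OCc2ccccc2)c2c(=O)c(OCc3ccccc3)c(-c3ccc(OC)cc3)oc12 | intermediate
9 | 3-benzyloxy-2-(Flv-methyl)cyclobut-2-en-1-one | O=C1CC(OCc2ccccc2)=C1Cc1c(OCc2ccccc2)cc(OCc2ccccc2)c2c(=O)c(OCc3ccccc3)c(-c3ccc(OC)cc3)oc12 | intermediate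
10 | chloroacetaldehyde dimethyl acetal | COC(CCl)OC | starting material
11 | sodium methoxyacetylide (formed in the flask) | [Na+].[C-]#COC | intermediate
12 | 1-methoxyprop-1-yne | CC#COC | intermediate
13 | 3-benzyloxy-2-(Flv-methyl)buta-1,3-dien-1-one, the vinylketene (formed in the flask) | C=C(OCc1ccccc1)C(=C=O)Cc1c(OCc2ccccc2)cc(OCc2ccccc2)c2c(=O)c(OCc3ccccc3)c(-c3ccc(OC)cc3)oc12 | intermediate
14 | racemic 4-(1-benzyloxyethenyl)-3-methoxy-2-methyl-4-(Flv-methyl)cyclobut-2-en-1-one (formed in the flask) | COC1=C(C)C(=O)C1(Cc1c(OCc2ccccc2)cc(OCc2ccccc2)c2c(=O)c(OCc3ccccc3)c(-c3ccc(OC)cc3)oc12)C(=C)OCc1ccccc1 | intermediate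
15 | (3E)-5-benzyloxy-3-methoxy-2-methyl-4-(Flv-methyl)hexa-1,3,5-trien-1-one, the dienylketene with ketene and benzyloxyvinyl groups cis (formed in the flask) | O=C=C(C)/C(OC)=C(/Cc1c(OCc2ccccc2)cc(OCc2ccccc2)c2c(=O)c(OCc3ccccc3)c(-c3ccc(OC)cc3)oc12)C(=C)OCc1ccccc1 | intermediate
16 | 5-benzyloxy-3-methoxy-2-methyl-4-(Flv-methyl)cyclohexa-2,4-dien-1-one (formed in the flask) | COC1=C(C)C(=O)CC(OCc2ccccc2)=C1Cc1c(OCc2ccccc2)cc(OCc2ccccc2)c2c(=O)c(OCc3ccccc3)c(-c3ccc(OC)cc3)oc12 | intermediate
17 | 8-(6-benzyloxy-4-hydroxy-2-methoxy-3-methylbenzyl)-3,5,7-tri-O-benzylkaempferide | COc1c(C)c(O)cc(OCc2ccccc2)c1Cc1c(OCc2ccccc2)cc(OCc2ccccc2)c2c(=O)c(OCc3ccccc3)c(-c3ccc(OC)cc3)oc12 | intermediate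
18 | 8-(6-benzyloxy-4-hydroxy-5-iodo-2-methoxy-3-methylbenzyl)-3,5,7-tri-O-benzylkaempferide | COc1c(C)c(O)c(I)c(OCc2ccccc2)c1Cc1c(OCc2ccccc2)cc(OCc2ccccc2)c2c(=O)c(OCc3ccccc3)c(-c3ccc(OC)cc3)oc12 | intermediate
19 | 8-(4,6-dibenzyloxy-5-iodo-2-methoxy-3-methylbenzyl)-3,5,7-tri-O-benzylkaempferide | COc1c(C)c(OCc2ccccc2)c(I)c(OCc2ccccc2)c1Cc1c(OCc2ccccc2)cc(OCc2ccccc2)c2c(=O)c(OCc3ccccc3)c(-c3ccc(OC)cc3)oc12 | intermediate
20 | 1-benzyloxy-4-ethynylbenzene | C#Cc1ccc(OCc2ccccc2)cc1 | starting material
21 | 1-[2,6-dibenzyloxy-4-methoxy-5-methyl-3-(Flv-methyl)phenyl]-3-(4-benzyloxyphenyl)prop-2-yn-1-one | COc1c(C)c(OCc2ccccc2)c(C(=O)C#Cc2ccc(OCc3ccccc3)cc2)c(OCc2ccccc2)c1Cc1c(OCc2ccccc2)cc(OCc2ccccc2)c2c(=O)c(OCc3ccccc3)c(-c3ccc(OC)cc3)oc12 | intermediate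
22 | 1-[2,6-dibenzyloxy-4-methoxy-5-methyl-3-(Flv-methyl)phenyl]-3-(4-benzyloxyphenyl)propan-1-one (formed in the flask) | COc1c(C)c(OCc2ccccc2)c(C(=O)CCc2ccc(OCc3ccccc3)cc2)c(OCc2ccccc2)c1Cc1c(OCc2ccccc2)cc(OCc2ccccc2)c2c(=O)c(OCc3ccccc3)c(-c3ccc(OC)cc3)oc12 | intermediate
23 | 4'''-hydroxytrianguletin | COc1ccc(-c2oc3c(Cc4c(O)c(C(=O)CCc5ccc(O)cc5)c(O)c(C)c4OC)c(O)cc(O)c3c(=O)c2O)cc1 | target

**Step count and risks**

Total step count: 11. Longest linear sequence: 9 steps (1, 2, 4, 5, 7, 8, 9, 10, 11 from kaempferide); steps 3 and 6 are side branches.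

Steps most likely to fail:

1. Step 7. The vinylogous-ester cyclobutenone may open more slowly than the ynol ether is consumed thermally, or the ketenes may be captured by the newly formed phenol instead of the alkyne. The fallback gives up the ring-forming step and brings ring D in preformed; it sets out from 1 and comes back at 23. Commercial 2-methylphloroglucinol would be C-acylated with 3-(4-hydroxyphenyl)propanoic acid in BF3·OEt2 (Friedel–Crafts acylation) to 3'-methylphloretin F1. Its non-chelated, most acidic 4'-hydroxyl would be methylated (Me2SO4, K2CO3, acetone) to 1-(2,6-dihydroxy-4-methoxy-3-methylphenyl)-3-(4-hydroxyphenyl)propan-1-one F2. Kaempferide 1 would be converted by a Mannich reaction (Me2NH, CH2O, EtOH) into 8-(dimethylaminomethyl)kaempferide F3. Heating F3 with F2 in dioxane should expel dimethylamine to give the kaempferide 7,8-ortho-quinone methide F4, which alkylates the one free ring carbon of F2 and gives 23 directly.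

2. Step 4. Condensation of the hindered, electron-rich aldehyde may lag behind self-condensation of the free dione, or the alkylidene dione may add a second dione before hydride transfer. The fallback forms the same C–C bond by cross-coupling; it sets out from 4 and 6 and comes back at 9. Aldehyde 4 would be reduced with NaBH4 to 8-(hydroxymethyl)-3,5,7-tri-O-benzylkaempferide F5 and converted with PBr3 into 8-(bromomethyl)-3,5,7-tri-O-benzylkaempferide F6; zinc dust and LiCl in THF would give the benzylic zinc bromide F7. Dione 6 would be O-benzylated as in step 5 to 3-benzyloxycyclobut-2-en-1-one F8 and brominated at C2 with NBS to 3-benzyloxy-2-bromocyclobut-2-en-1-one F9. Negishi coupling of F7 with F9 (Pd(PPh3)4, THF) should give 9.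

3. Step 10. Oxidative addition at the iodide flanked by two benzyloxy groups may be slow, so that alkynylation without CO insertion or reductive loss of iodine takes over. The fallback installs the carbonyl carbon by formylation; it sets out from 17 and comes back at 21. Ortho-formylation of phenol 17 (MgCl2, Et3N, paraformaldehyde, MeCN, reflux; Casnati–Skattebøl conditions) should give the ring-D salicylaldehyde F10, and benzylation (BnBr, K2CO3) its benzyl ether F11. The lithium acetylide F12, made from 20 and n-BuLi, would add to the aldehyde at −78 °C to give the racemic propargylic alcohol F13, and MnO2 would oxidize it to 21.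

**Further compounds**

F1 | step 7 | 3'-methylphloretin, 1-(2,4,6-trihydroxy-3-methylphenyl)-3-(4-hydroxyphenyl)propan-1-one | Cc1c(O)cc(O)c(C(=O)CCc2ccc(O)cc2)c1O
F2 | step 7 | 1-(2,6-dihydroxy-4-methoxy-3-methylphenyl)-3-(4-hydroxyphenyl)propan-1-one | COc1cc(O)c(C(=O)CCc2ccc(O)cc2)c(O)c1C
F3 | step 7 | 8-(dimethylaminomethyl)kaempferide | COc1ccc(-c2oc3c(CN(C)C)c(O)cc(O)c3c(=O)c2O)cc1
F4 | step 7 | kaempferide 7,8-ortho-quinone methide | C=C1C(=O)C=C(O)C2=C1OC(c1ccc(OC)cc1)=C(O)C2=O
F5 | step 4 | 8-(hydroxymethyl)-3,5,7-tri-O-benzylkaempferide | OCc1c(OCc2ccccc2)cc(OCc2ccccc2)c2c(=O)c(OCc3ccccc3)c(-c3ccc(OC)cc3)oc12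
F6 | step 4 | 8-(bromomethyl)-3,5,7-tri-O-benzylkaempferide | BrCc1c(OCc2ccccc2)cc(OCc2ccccc2)c2c(=O)c(OCc3ccccc3)c(-c3ccc(OC)cc3)oc12
F7 | step 4 | (Flv-methyl)zinc bromide | Br[Zn]Cc1c(OCc2ccccc2)cc(OCc2ccccc2)c2c(=O)c(OCc3ccccc3)c(-c3ccc(OC)cc3)oc12
F8 | step 4 | 3-benzyloxycyclobut-2-en-1-one | O=C1CC(OCc2ccccc2)=C1
F9 | step 4 | 3-benzyloxy-2-bromocyclobut-2-en-1-one | O=C1CC(OCc2ccccc2)=C1Br
F10 | step 10 | 8-(6-benzyloxy-5-formyl-4-hydroxy-2-methoxy-3-methylbenzyl)-3,5,7-tri-O-benzylkaempferide | COc1c(C)c(O)c(C=O)c(OCc2ccccc2)c1Cc1c(OCc2ccccc2)cc(OCc2ccccc2)c2c(=O)c(OCc3ccccc3)c(-c3ccc(OC)cc3)oc12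
F11 | step 10 | 8-(4,6-dibenzyloxy-5-formyl-2-methoxy-3-methylbenzyl)-3,5,7-tri-O-benzylkaempferide | COc1c(C)c(OCc2ccccc2)c(C=O)c(OCc2ccccc2)c1Cc1c(OCc2ccccc2)cc(OCc2ccccc2)c2c(=O)c(OCc3ccccc3)c(-c3ccc(OC)cc3)oc12
F12 | step 10 | lithium (4-benzyloxyphenyl)acetylide | [Li+].[C-]#Cc1ccc(OCc2ccccc2)cc1
F13 | step 10 | racemic 1-[2,6-dibenzyloxy-4-methoxy-5-methyl-3-(Flv-methyl)phenyl]-3-(4-benzyloxyphenyl)prop-2-yn-1-ol | COc1c(C)c(OCc2ccccc2)c(C(O)C#Cc2ccc(OCc3ccccc3)cc2)c(OCc2ccccc2)c1Cc1c(OCc2ccccc2)cc(OCc2ccccc2)c2c(=O)c(OCc3ccccc3)c(-c3ccc(OC)cc3)oc12
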